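The data come from a simulation for an exercise, noise included.

If the chains were to reach the length asked, two things counted: how much free monomer went into chains, and how many chains shared it.

| setting | Saturday's | flask |
|---|---|---|
| free monomer | 0.36 M | 0.36 M |
| pre-initiator | 4.5 mM | 9.0 mM |
| remark | run made earlier |  |
| time |  | 6.0 h |

Saturday's run (percent of the free monomer charged)

| time / min | monomer in chains / % | free monomer / % |
|---|---|---|
| 8.00 | 0 | 97.5 |
| 15.0 | 0 | 94.5 |
| 30.0 | 2.2 | 89.2 |
| 60.0 | 6.4 | 75.6 |
| 120 | 19.2 | 48.1 |

(readings scatter by 1 percentage point)

* whether the average number of monomer units in a chain (chains begun, living or dead) reaches 20 by 6.0 h (yes / no)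
* average number of monomer units in a chain (chains begun, living or dead) at 6.0 h

- the average divides the monomer in chains by the number of chains begun, living and dead together
- what was read earlier has a scatter of 1 percentage point, one standard deviation
- steps under discussion: pre-initiator <-> initiator; free monomer + initiator -> living end + monomer in chains; free monomer + living end -> monomer in chains + living end; free monomer -> uncatalysed product
- the earlier runs do not show the number of chains; that part of a forecast is a guess
- no earlier run changes the charge of pre-initiator; that part of a forecast is a guess

I reckoned in rates. Saturday's run showed 0% in chains at 15.0 min, so I read its early loss as the uncatalysed rate, in logarithms: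

uncatalysed rate = ln(1/94.5%) / 15.0 min = 0.226 h⁻¹

I took chain growth and the uncatalysed loss to be each first order in free monomer, so the falling free monomer cancels from the ratio of their rates. Saturday's readings gave that ratio as 0.447 over the span from 30.0 min to 60.0 min, then 0.871 from 60.0 min to 120 min. The second span's midpoint lies twice as late, so I let the ratio grow in proportion to time. I guessed that it also scales with the charge, which is twice Saturday's in this flask:

ratio at 1.90 h = 2.20

This chain ratio, free monomer entering chains per free monomer turned into uncatalysed product, is a selectivity factor. Accumulated to 6.0 h, my two reckoned rates brought free monomer down by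

2.64 powers of ten.

Taking that ratio as typical, I reckoned 68.8% of the free monomer charged to end in chains. Each chain begun uses one initiator, so if the whole charge of pre-initiator began chains, my estimate of the average was 27.5, more than 20. I said yes, and went no further than that estimate, since the chain count was a guess.

The forecast said yes and 150, noting “The chain count is a guess”; my 27.5 was a low-end estimate, not a forecast of the average.

The flask gave yes and 48.6.

    pre-initiator ⇌ initiator (K = 9.85, k = 8.56 × 10⁻⁵ s⁻¹)
    free monomer + initiator → living end + monomer in chains (k = 0.00197 M⁻¹ s⁻¹)
    free monomer + living end → monomer in chains + living end, rate k3*[living end]*[free monomer] (k = 0.0548 M⁻¹ s⁻¹)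
    free monomer → uncatalysed product (k = 6.06 × 10⁻⁵ s⁻¹)

My chain ratio of 2.20 stood in the flask at 2.5 at 1.90 h, but at 6.0 h the flask showed 4.0, below the 6.95 that growth in proportion to time had given. At 6.0 h the flask held monomer in chains at 60.3% beside uncatalysed product at 39.1%, with living ends at 0.00446 M.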